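## The problem

Andavadoic acid (25) is a 3,3,5,5-tetrasubstituted 1,2-dioxolane. In the numbering used throughout, the ring is O1–O2–C3–C4–C5; C3 carries a methyl group and the acetic acid arm (C2, C1), C5 carries a methyl group and the 10-phenyldecyl chain (C1′ to C10′), and the two methyl groups are trans (3R,5S). Both stereocentres are fully substituted C–O carbons flanking C4H2, so neither can be epimerised or corrected once made. At each of them the groups to be told apart are a methyl and a primary alkyl arm, so 1,3-induction across the ring is weak in either direction and each centre needs its own dependable source of configuration. The O–O bond rules out catalytic hydrogenation, low-valent metals, stoichiometric phosphines and strong hydride donors at ambient temperature. The carboxyl group stands beta to a peroxide oxygen, so strong base at the carbonyl stage invites ring-opening elimination across C2–C3, and the unfunctionalised chain means that any alkene left by chain building must be removed with diimide. The enabling feature is C5: a quaternary C–O carbon bearing a methyl and the chain start C1′H2 is the pattern left when the terminal oxygen of a C3 hydroperoxide adds to the substituted carbon of a 2-methylallyl group with a metal on the CH2 terminus. With divalent palladium, O1–C5 formation closes the ring, and the CH2–Pd bond on C1′, which has no beta-hydrogen, can take up carbon monoxide to form C1′–C2′.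

## Retrosynthesis

**C1 oxidation level and the O–Si bond.** The carboxyl group of 25 is taken back to the primary alcohol 23 and this to the silyl ether 22. No skeletal bond is cut. The purpose is to keep the beta-peroxy carbonyl out of the route until the last step, after every basic operation. The forward steps are a fluoride desilylation and a peroxide-tolerant oxidation of alcohol to acid.

**C2′=C3′.** Compound 22 is taken back through the Z-alkene 21 to the aldehyde 17 and the ylide 20, which comes from the phosphonium salt 19 and (8-bromooctyl)benzene (18). A cut nearer the ring (C5–C1′) would have to create a quaternary centre, and a cut further out would need a functionalised chain on the dioxolane. Couplings of sp3 partners would bring organometallic reagents next to the O–O bond. The precursor 17 is simpler by nine carbons. The forward reaction needs carbonyl addition to outrun enolisation; alkene geometry is irrelevant because diimide removes the double bond.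

**C2′ oxidation level.** Aldehyde 17 is taken back to the methyl ester 16, the form in which the carbonylation delivers C2′. A half-reduction at low temperature is required that leaves the di-tertiary peroxide alone.

**O1–C5 and C1′–C2′ (key disconnection).** Ester 16 is cut to the homoallylic hydroperoxide 13, carbon monoxide (14) and methanol (15). Against the neighbouring cuts (C–C bond formation at the ring carbons through peroxycarbenium ions, or double C–O bond formation), this one removes the ring and the first chain carbon together. It leaves an acyclic precursor with a single stereocentre whose two arms are already different, a silyl ether and an alkene. The forward reaction must add the peroxide oxygen 5-exo to the substituted alkene carbon, choose the alkene face under ligand control, trap the alkylpalladium with CO before it reverts, and keep palladium divalent.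

**O2–C3 and O–Si.** Hydroperoxide 13 is taken back to the hydroperoxy alcohol 12, and this to the oxetane 10 and hydrogen peroxide (11). A tertiary hydroperoxide of defined configuration cannot be made by substitution of an unstrained alcohol derivative; the strain of the four-membered ring allows opening at the tertiary carbon with inversion. The forward steps must deliver peroxide to the tertiary carbon without engaging the 2-methylallyl alkene, and then silylate the primary alcohol beside a free hydroperoxide.

**Oxetane C–O, C2–H and the epoxide.** Oxetane 10 is taken back through tosylate 9, diol 8 and epoxy alcohol 7 to the dienol 6. The tertiary carbinol centre thus comes from Sharpless epoxidation of an E-trisubstituted allylic alcohol, the most dependable source of a methyl-bearing tertiary C–O centre. A direct enantioselective 2-methylallylation of the corresponding methyl ketone would be shorter but would have to tell methyl from a primary alkyl group. Forward, hydride must go to C2 of the epoxy alcohol, sulfonylation must be selective for the primary hydroxyl, and the ring must close 4-exo-tet.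

**C3–CH3, C1–C2 and C3–C4.** Dienol 6 is taken back to the enyne 3 (methyl and hydroxymethyl added across the alkyne), and 3 to 3-chloro-2-methylprop-1-ene (1) and ethynylmagnesium bromide (2). Methylalumination fixes the E geometry that the epoxidation needs. The 2-methylallyl unit is symmetrical to allylic transposition, so the coupling has no regiochemical issue.

## Roads not taken

**Alternative 1:** Both exocyclic C–C bonds at the ring carbons (C5–C1′ and C3–C2) are cut, back to the bis-methyl peroxyketal A1, 3,5-dimethoxy-3,5-dimethyl-1,2-dioxolane, which is available in one operation from a commercial 1,3-diketone and 11. Forward, a chiral silylium Lewis acid with a confined imidodiphosphorimidate counter-anion would ionise each ketal in turn and allyltrimethylsilane A2 would add twice to give the C2-symmetric diallyl dioxolane A3.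
- Merits: the ring is bought almost ready-made, allylation of 3-alkoxy-1,2-dioxolanes under Lewis acids is known in racemic form, and both centres would come from one catalyst. This road reaches the ring in far fewer steps than the chosen one.
- Weak points: two consecutive additions to planar tertiary peroxycarbenium ions must each be face-selective under counter-anion control, for which there is no precedent. The cis product is meso and is lost. The two allyl groups of A3 are homotopic, so one must be cleaved to the acid and the other extended in statistical operations, and diimide cannot saturate one alkene while sparing the other.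
- Comparison: the chosen plan is longer, but its arms are born different (ester and silyl ether), only one centre depends on unproven catalysis, and a shortfall there shows up as a separable diastereomer.

**Alternative 2:** Both ring C–O bonds (O2–C3 and O1–C5) are cut, back to the C2-symmetric bis-oxetane A4 and 11. Forward, silyl triflate-activated hydrogen peroxide would open one oxetane at its tertiary carbon and the new hydroperoxide would open the second in a 5-exo closure, giving the diol A5.
- Merits: both events are of known types, both centres come from Sharpless chemistry, and C2 symmetry raises enantiopurity because the minor enantiomer is diverted into a meso compound. In stereochemical reliability this road is better than the chosen one.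
- Weak points: A4 needs a two-directional synthesis from a skipped dienediol that is itself laborious. The free hydroxyl formed in the first opening can compete for the second oxetane (6-exo), and hydrogen peroxide can open both rings intermolecularly. The two hydroxyethyl arms of A5 are homotopic, so a statistical monoprotection is unavoidable, and the chain must still be grown from a two-carbon arm by oxidation and olefination.
- Comparison: the chosen plan avoids the statistical step and delivers the chain arm directly at the carbonyl level. If step 9 cannot be made selective, this road is the natural retreat; the monosilyl ether of A5 is compound F6 of the fallbacks.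

**Alternative 3:** C4–C5 and O2–C3 are cut, back to the silyl peroxyketal A6 (which carries the whole chain) and the isoprenol silyl ether A7. Forward, a chiral Lewis acid would ionise A6, the CH2 terminus of A7 would attack the peroxycarbenium carbon, and the silylperoxy oxygen would close onto the tertiary cation, giving A8, which is identical with 22 of the present route.
- Merits: this is the most convergent plan. The racemic annulation of silyl peroxyketals with 1,1-disubstituted alkenes under tin tetrachloride is known, and A8 is two steps from the target. In step economy it is clearly superior.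
- Weak points: two quaternary centres form in one stepwise event. The first bond must tell methyl from a long alkyl group on a freely rotating acyclic cation, and the ring closure must tell methyl from silyloxyethyl. No handle exists for absolute control, the four stereoisomers are hard to separate, and the tertiary cation can also lose a proton.
- Comparison: the chosen plan costs roughly eight more steps, but C3 is fixed by a known method before the ring exists, so the new step has only one centre to control and its errors are diastereomers, not enantiomers.

Key step: step 9

Remark: palladium-bound species of the catalytic cycle in step 9 and short-lived alkoxide, aluminate and oxaphosphetane stages are described in the Why lines; the non-isolated intermediates 4, 5, 20 and 24 carry numbers.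

## Route

Step 1
Reactants: 1 3-chloro-2-methylprop-1-ene; 2 ethynylmagnesium bromide
Product: 3 2-methylpent-1-en-4-yne
Conditions: CuCl (5 mol %), THF, 0 to 50 °C; pentane extraction, water washes, fractional distillation
Reagents that add atoms: none
Why: Copper-catalysed coupling of an allylic chloride with an alkynyl Grignard reagent; the 2-methylallyl unit is symmetrical to allylic transposition, so direct and transposed substitution give the same skipped enyne, and the moderate temperature avoids isomerisation to the allene.

Step 2
Reactants: 3 2-methylpent-1-en-4-yne
Product: 6 (2E)-3,5-dimethylhexa-2,5-dien-1-ol, via alkenyldimethylalane 4 (not isolated), via lithium alkenylalanate 5 (not isolated)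
Conditions: Me3Al, Cp2ZrCl2 (20 mol %), CH2Cl2, 0 °C to rt; volatiles removed; n-BuLi, THF–hexane, −78 °C; (CH2O)n, −78 °C to rt
Reagents that add atoms: trimethylaluminium C[Al](C)C; formaldehyde (as paraformaldehyde) C=O
Why: Negishi zirconium-catalysed carboalumination adds methyl and aluminium syn across the terminal alkyne with methyl on the internal carbon, and the alanate adds to formaldehyde with retention, which fixes the E geometry; the 1,1-disubstituted alkene is inert to the achiral zirconocene under these conditions.

Step 3
Reactants: 6 (2E)-3,5-dimethylhexa-2,5-dien-1-ol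
Product: 7 [(2S,3S)-3-methyl-3-(2-methylprop-2-en-1-yl)oxiran-2-yl]methanol
Conditions: Ti(OiPr)4 (10 mol %), L-(+)-diethyl tartrate (12 mol %), tBuOOH, 4 Å molecular sieves, CH2Cl2, −20 °C
Reagents that add atoms: tert-butyl hydroperoxide CC(C)(C)OO
Why: Sharpless asymmetric epoxidation; with the L-(+)-tartrate an E-trisubstituted allylic alcohol of this substitution pattern gives the (2S,3S)-epoxide, and the isolated alkene is not touched because oxygen transfer needs the titanium-bound allylic alkoxide.

Step 4
Reactants: 7 [(2S,3S)-3-methyl-3-(2-methylprop-2-en-1-yl)oxiran-2-yl]methanol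
Product: 8 (3S)-3,5-dimethylhex-5-ene-1,3-diol
Conditions: NaAlH2(OCH2CH2OMe)2, THF, 0 °C to rt
Reagents that add atoms: none
Why: Hydroxyl-directed reductive opening of a 2,3-epoxy alcohol; hydride is delivered from the alkoxyaluminate to C2, the less substituted epoxide carbon, so the 1,3-diol results and the C3–O bond with its configuration is retained.

Step 5
Reactants: 8 (3S)-3,5-dimethylhex-5-ene-1,3-diol
Product: 9 (3S)-3-hydroxy-3,5-dimethylhex-5-en-1-yl 4-methylbenzenesulfonate
Conditions: TsCl, Et3N, DMAP (cat.), CH2Cl2, 0 °C
Reagents that add atoms: 4-methylbenzenesulfonyl chloride Cc1ccc(cc1)S(=O)(=O)Cl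
Why: Selective sulfonylation of the primary hydroxyl; the tertiary hydroxyl does not react under these conditions.

Step 6
Reactants: 9 (3S)-3-hydroxy-3,5-dimethylhex-5-en-1-yl 4-methylbenzenesulfonate
Product: 10 (2S)-2-methyl-2-(2-methylprop-2-en-1-yl)oxetane
Conditions: KOtBu, THF, 0 °C to rt
Reagents that add atoms: none
Why: Intramolecular Williamson etherification (4-exo-tet); the tertiary alkoxide displaces the primary tosylate, so the stereocentre is not involved.

Step 7
Reactants: 10 (2S)-2-methyl-2-(2-methylprop-2-en-1-yl)oxetane; 11 hydrogen peroxide
Product: 12 (3R)-3-hydroperoxy-3,5-dimethylhex-5-en-1-ol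
Conditions: H2O2 (anhydrous in Et2O, excess), Me3SiOSO2CF3 (20 mol %), Et2O, −78 to −40 °C
Reagents that add atoms: none
Why: Lewis acid-promoted perhydrolysis of a 2,2-disubstituted oxetane; the activated ring is opened at the tertiary carbon with inversion, and excess peroxide at low temperature is meant to keep capture ahead of full ionisation and of participation by the homoallylic alkene.

Step 8
Reactants: 12 (3R)-3-hydroperoxy-3,5-dimethylhex-5-en-1-ol
Product: 13 tert-butyl{[(3R)-3-hydroperoxy-3,5-dimethylhex-5-en-1-yl]oxy}diphenylsilane
Conditions: tBuPh2SiCl (1.05 equiv), imidazole, CH2Cl2, −20 to 0 °C; brief K2CO3–MeOH wash at 0 °C if needed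
Reagents that add atoms: tert-butyl(chloro)diphenylsilane CC(C)(C)[Si](Cl)(c1ccccc1)c1ccccc1
Why: Silyl ether formation at the unhindered and more basic primary hydroxyl with a bulky chlorosilane and a weak base that does not generate the peroxy anion; any O–O–Si linkage formed is expected to be the more labile one and to be returned to the hydroperoxide by mild methanolysis.

Step 9
Reactants: 13 tert-butyl{[(3R)-3-hydroperoxy-3,5-dimethylhex-5-en-1-yl]oxy}diphenylsilane; 14 carbon monoxide; 15 methanol
Product: 16 methyl 2-[(3R,5S)-5-{2-[(tert-butyldiphenylsilyl)oxy]ethyl}-3,5-dimethyl-1,2-dioxolan-3-yl]acetate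
Conditions: Pd(OCOCF3)2 (10 mol %), enantiopure 2,2′-bis(4-benzyl-4,5-dihydro-1,3-oxazol-2-yl)-1,1′-binaphthyl (20 mol %, antipode fixed by screening), p-benzoquinone (4 equiv), CO (1 atm), MeOH–CH2Cl2, 0 °C to rt
Reagents that add atoms: none
Why: Proposed new method: divalent palladium carrying the chiral bis(oxazoline) binds the 2-methylallyl alkene and the terminal hydroperoxide oxygen adds to the substituted carbon (Wacker-type oxypalladation, 5-exo-trig), closing the ring O1–O2–C3–C4–C5 and leaving a CH2–Pd bond on C1′; because C5 is now quaternary this alkyl has no beta-hydrogen, so under CO it inserts to an acylpalladium that methanol cleaves to the methyl ester, and zerovalent palladium is returned to the divalent state by p-benzoquinone. The closest known reaction types are the cyclisation of unsaturated tertiary hydroperoxides to cyclic peroxides under divalent palladium with a quinone, and the enantioselective oxypalladation–methoxycarbonylation of 1,1-disubstituted alkenes by phenols and alcohols under Pd(OCOCF3)2 with chiral bis(oxazoline) ligands; new here is a hydroperoxide as nucleophile with carbonylative capture, closing a 1,2-dioxolane. The new centre C5 is set by the ligand, which selects the alkene face that palladium occupies; the C3 centre (methyl against silyloxyethyl) should bias this only weakly, so both ligand antipodes are to be run and the one giving the trans-dimethyl product kept, the cis isomer being a diastereomer removable by chromatography. Regioselectivity rests on the 1,1-disubstituted alkene (oxygen to the carbon that best bears positive charge, 5-exo over 6-endo), and chemoselectivity on the silyl ether, which keeps the arm oxygen out of a competing 6-exo closure. The O–O bond is spared only while palladium stays divalent, hence the excess of quinone and the CO atmosphere for fast capture of the alkyl.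

Step 10
Reactants: 16 methyl 2-[(3R,5S)-5-{2-[(tert-butyldiphenylsilyl)oxy]ethyl}-3,5-dimethyl-1,2-dioxolan-3-yl]acetate
Product: 17 2-[(3R,5S)-5-{2-[(tert-butyldiphenylsilyl)oxy]ethyl}-3,5-dimethyl-1,2-dioxolan-3-yl]acetaldehyde
Conditions: iBu2AlH (1.1 equiv), CH2Cl2, −78 °C; MeOH, then aq. KNaC4H4O6
Reagents that add atoms: none
Why: Low-temperature half-reduction of an ester; the tetrahedral aluminium hemiacetal persists at −78 °C and releases the aldehyde on work-up, and a peroxide flanked by two fully substituted carbons is not attacked by the hydride at this temperature.

Step 11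
Reactants: 18 (8-bromooctyl)benzene
Product: 19 triphenyl(8-phenyloctyl)phosphonium bromide
Conditions: PPh3, MeCN, reflux
Reagents that add atoms: triphenylphosphine c1ccc(cc1)P(c1ccccc1)c1ccccc1
Why: Quaternisation of triphenylphosphine by a primary bromide (SN2).

Step 12
Reactants: 19 triphenyl(8-phenyloctyl)phosphonium bromide; 17 2-[(3R,5S)-5-{2-[(tert-butyldiphenylsilyl)oxy]ethyl}-3,5-dimethyl-1,2-dioxolan-3-yl]acetaldehyde
Product: 21 tert-butyl{2-[(3S,5S)-3,5-dimethyl-5-[(2Z)-10-phenyldec-2-en-1-yl]-1,2-dioxolan-3-yl]ethoxy}diphenylsilane, via phosphonium ylide 20 (not isolated)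
Conditions: NaN(SiMe3)2, THF, 0 °C; then 17, −78 to 0 °C
Reagents that add atoms: none
Why: Wittig olefination with a lithium-free unstabilised ylide, which should add to the aldehyde at −78 °C faster than it deprotonates the alpha-position and give mainly the Z-alkene; the geometry is of no consequence because the alkene is reduced next, and the phosphorus stays pentavalent and so does not reduce the peroxide.

Step 13
Reactants: 21 tert-butyl{2-[(3S,5S)-3,5-dimethyl-5-[(2Z)-10-phenyldec-2-en-1-yl]-1,2-dioxolan-3-yl]ethoxy}diphenylsilane
Product: 22 tert-butyl{2-[(3S,5S)-3,5-dimethyl-5-(10-phenyldecyl)-1,2-dioxolan-3-yl]ethoxy}diphenylsilane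
Conditions: KO2CN=NCO2K (excess), AcOH, MeOH–CH2Cl2, 0 °C to rt
Reagents that add atoms: none
Why: Diimide reduction; concerted syn transfer of two hydrogens saturates the disubstituted alkene and leaves the O–O bond and the arene untouched, where catalytic hydrogenation would cleave the peroxide.

Step 14
Reactants: 22 tert-butyl{2-[(3S,5S)-3,5-dimethyl-5-(10-phenyldecyl)-1,2-dioxolan-3-yl]ethoxy}diphenylsilane
Product: 23 2-[(3S,5S)-3,5-dimethyl-5-(10-phenyldecyl)-1,2-dioxolan-3-yl]ethan-1-ol
Conditions: Bu4NF, THF, 0 °C to rt
Reagents that add atoms: none
Why: Fluoride cleavage of the silyl ether; the peroxide carbons carry no hydrogen, so base-induced peroxide fragmentation has no pathway.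

Step 15
Reactants: 23 2-[(3S,5S)-3,5-dimethyl-5-(10-phenyldecyl)-1,2-dioxolan-3-yl]ethan-1-ol
Product: 25 andavadoic acid (2-[(3R,5S)-3,5-dimethyl-5-(10-phenyldecyl)-1,2-dioxolan-3-yl]acetic acid), via peroxy aldehyde 24 (not isolated)
Conditions: TEMPO (20 mol %), PhI(OAc)2 (2.2 equiv), MeCN–H2O, rt
Reagents that add atoms: water O
Why: Oxoammonium-mediated oxidation of a primary alcohol through the aldehyde and its hydrate to the carboxylic acid under near-neutral conditions, which spare the dialkyl peroxide and the phenyl ring (a ruthenium tetroxide oxidation would attack the arene).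

## Compound list

Descriptors of the dioxolanes change along the route only because substituent priorities change; no centre is inverted after step 9, and the methyl groups are trans throughout.

1 | 3-chloro-2-methylprop-1-ene | C=C(C)CCl | starting material
2 | ethynylmagnesium bromide | C#C[Mg]Br | starting material
3 | 2-methylpent-1-en-4-yne | C=C(C)CC#C | intermediate
4 | dimethyl[(1E)-2,4-dimethylpenta-1,4-dien-1-yl]alumane | C[Al](C)/C=C(\C)CC(C)=C | intermediate (not isolated)
5 | lithium butyl[(1E)-2,4-dimethylpenta-1,4-dien-1-yl]dimethylaluminate | [Li+].CCCC[Al-](C)(C)/C=C(\C)CC(C)=C | intermediate (not isolated)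
6 | (2E)-3,5-dimethylhexa-2,5-dien-1-ol | C=C(C)C/C(C)=C/CO | intermediate
7 | [(2S,3S)-3-methyl-3-(2-methylprop-2-en-1-yl)oxiran-2-yl]methanol | C=C(C)C[C@]1(C)O[C@H]1CO | intermediate
8 | (3S)-3,5-dimethylhex-5-ene-1,3-diol | C=C(C)C[C@@](C)(CCO)O | intermediate
9 | (3S)-3-hydroxy-3,5-dimethylhex-5-en-1-yl 4-methylbenzenesulfonate | C=C(C)C[C@@](C)(CCOS(=O)(=O)c1ccc(C)cc1)O | intermediate
10 | (2S)-2-methyl-2-(2-methylprop-2-en-1-yl)oxetane | C=C(C)C[C@@]1(C)CCO1 | intermediate
11 | hydrogen peroxide | OO | starting material
12 | (3R)-3-hydroperoxy-3,5-dimethylhex-5-en-1-ol | C=C(C)C[C@](C)(CCO)OO | intermediate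
13 | tert-butyl{[(3R)-3-hydroperoxy-3,5-dimethylhex-5-en-1-yl]oxy}diphenylsilane | C=C(C)C[C@](C)(CCO[Si](c1ccccc1)(c1ccccc1)C(C)(C)C)OO | intermediate
14 | carbon monoxide | [C-]#[O+] | starting material
15 | methanol | CO | starting material
16 | methyl 2-[(3R,5S)-5-{2-[(tert-butyldiphenylsilyl)oxy]ethyl}-3,5-dimethyl-1,2-dioxolan-3-yl]acetate | C[C@]1(CC(=O)OC)C[C@](C)(CCO[Si](c2ccccc2)(c2ccccc2)C(C)(C)C)OO1 | intermediate
17 | 2-[(3R,5S)-5-{2-[(tert-butyldiphenylsilyl)oxy]ethyl}-3,5-dimethyl-1,2-dioxolan-3-yl]acetaldehyde | C[C@]1(CC=O)C[C@](C)(CCO[Si](c2ccccc2)(c2ccccc2)C(C)(C)C)OO1 | intermediate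
18 | (8-bromooctyl)benzene | BrCCCCCCCCc1ccccc1 | starting material
19 | triphenyl(8-phenyloctyl)phosphonium bromide | [Br-].c1ccc(cc1)CCCCCCCC[P+](c1ccccc1)(c1ccccc1)c1ccccc1 | intermediate
20 | triphenyl(8-phenyloctylidene)-λ5-phosphane | c1ccc(cc1)CCCCCCCC=P(c1ccccc1)(c1ccccc1)c1ccccc1 | intermediate (not isolated)
21 | tert-butyl{2-[(3S,5S)-3,5-dimethyl-5-[(2Z)-10-phenyldec-2-en-1-yl]-1,2-dioxolan-3-yl]ethoxy}diphenylsilane | C[C@]1(C/C=C\CCCCCCCc2ccccc2)C[C@](C)(CCO[Si](c2ccccc2)(c2ccccc2)C(C)(C)C)OO1 | intermediate
22 | tert-butyl{2-[(3S,5S)-3,5-dimethyl-5-(10-phenyldecyl)-1,2-dioxolan-3-yl]ethoxy}diphenylsilane | C[C@]1(CCCCCCCCCCc2ccccc2)C[C@](C)(CCO[Si](c2ccccc2)(c2ccccc2)C(C)(C)C)OO1 | intermediate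
23 | 2-[(3S,5S)-3,5-dimethyl-5-(10-phenyldecyl)-1,2-dioxolan-3-yl]ethan-1-ol | C[C@]1(CCCCCCCCCCc2ccccc2)C[C@](C)(CCO)OO1 | intermediate
24 | 2-[(3R,5S)-3,5-dimethyl-5-(10-phenyldecyl)-1,2-dioxolan-3-yl]acetaldehyde | C[C@]1(CCCCCCCCCCc2ccccc2)C[C@](C)(CC=O)OO1 | intermediate (not isolated)
25 | andavadoic acid, 2-[(3R,5S)-3,5-dimethyl-5-(10-phenyldecyl)-1,2-dioxolan-3-yl]acetic acid | C[C@]1(CCCCCCCCCCc2ccccc2)C[C@](C)(CC(=O)O)OO1 | target

## Step count and least certain steps

Total: 15 steps. Longest linear sequence: 14 steps (steps 1 to 10 and 12 to 15); step 11 is the one-step preparation of the phosphonium salt.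

**Step 9 (key step, proposed new method).**
- Most likely failure: reduction of the hydroperoxide in place of oxypalladation. Oxygen transfer to CO, or O–O cleavage at palladium (the pathway by which palladium alkylperoxides oxidise alkenes), would consume the substrate before the ring closes. If the ring does close, poor facial selectivity at C5 is the next risk, because the C3 centre offers little help and a hydroperoxide is an untested nucleophile for these ligands.
- Fallback (known chemistry only): it sets out from oxetane 10 and returns at 16. Ozonolysis of 10 in CH2Cl2–MeOH at −78 °C turns the 2-methylallyl group into the hydroperoxy ketal (2R)-2-(2-hydroperoxy-2-methoxypropyl)-2-methyloxetane F1 (the oxetane centre is unchanged from 10). A catalytic amount of Me3SiOSO2CF3 then lets the tethered hydroperoxide open the oxetane at its tertiary carbon in a 5-exo closure with inversion, giving 2-[(3S)-5-methoxy-3,5-dimethyl-1,2-dioxolan-3-yl]ethan-1-ol F2 with the C3 configuration of the main route. Silylation with tBuPh2SiCl and imidazole, now with no hydroperoxide present, gives tert-butyl{2-[(3S)-5-methoxy-3,5-dimethyl-1,2-dioxolan-3-yl]ethoxy}diphenylsilane F3. TiCl4 at −78 °C ionises the ketal to the ring peroxycarbenium ion, which 1-(tert-butyldimethylsilyloxy)-1-methoxyethene captures to give 16 with its C5 epimer; the two are separated by chromatography.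
- This detour forgoes catalyst control at C5 and expects little substrate control. Because it branches at 10, it also stands behind steps 7 and 8.

**Step 8.**
- Most likely failure: competing silylation at the hydroperoxide oxygen, which is acidic and not much more hindered than the primary hydroxyl.
- Fallback: it sets out from 12 and returns at 13. 2-Methoxypropene with catalytic pyridinium p-toluenesulfonate caps the hydroperoxide as the peroxyketal (3R)-3-[(2-methoxypropan-2-yl)peroxy]-3,5-dimethylhex-5-en-1-ol F4; a mixed acetal formed at the primary alcohol is far more acid-labile and is removed by brief methanolysis. Silylation then gives tert-butyl({(3R)-3-[(2-methoxypropan-2-yl)peroxy]-3,5-dimethylhex-5-en-1-yl}oxy)diphenylsilane F5, and aqueous acetic acid in THF releases the hydroperoxide 13.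

**Step 10.**
- Most likely failure: over-reduction to the alcohol, or hydride attack on the O–O bond if the temperature rises.
- Fallback: it sets out from 16 and returns at 17. LiBH4 in THF–MeOH at 0 °C, a reagent that leaves dialkyl peroxides alone, reduces the ester fully to 2-[(3S,5S)-5-{2-[(tert-butyldiphenylsilyl)oxy]ethyl}-3,5-dimethyl-1,2-dioxolan-3-yl]ethan-1-ol F6. Oxidation with TEMPO and PhI(OAc)2 in dry CH2Cl2 stops at the aldehyde 17.

**Step 12.**
- Most likely failure: deprotonation of the beta-peroxy aldehyde by the ylide, followed by elimination that opens the ring across C1′–C5, competing with carbonyl addition.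
- Fallback: it avoids the aldehyde altogether, sets out from 16 and returns at 22. The ester is reduced to the alcohol F6 as described for step 10. Tf2O and 2,6-lutidine at −78 °C give 2-[(3S,5S)-5-{2-[(tert-butyldiphenylsilyl)oxy]ethyl}-3,5-dimethyl-1,2-dioxolan-3-yl]ethyl trifluoromethanesulfonate F7. (Oct-7-yn-1-yl)benzene F8, made from commercial (6-bromohexyl)benzene and LiC≡CH·H2NCH2CH2NH2 in DMSO, is lithiated with n-BuLi and alkylated by F7 in THF–N,N′-dimethylpropyleneurea at −78 to −20 °C. A lithium acetylide is a poor partner for attack on a peroxide flanked by two quaternary carbons. The product, tert-butyl{2-[(3S,5S)-3,5-dimethyl-5-(10-phenyldec-3-yn-1-yl)-1,2-dioxolan-3-yl]ethoxy}diphenylsilane F9, is saturated with excess diimide under the conditions of step 13 to give 22.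

## Further compounds

F1 | step 9 | (2R)-2-(2-hydroperoxy-2-methoxypropyl)-2-methyloxetane (both configurations at the ketal carbon) | COC(C)(OO)C[C@@]1(C)CCO1
F2 | step 9 | 2-[(3S)-5-methoxy-3,5-dimethyl-1,2-dioxolan-3-yl]ethan-1-ol (both configurations at C5) | COC1(C)C[C@](C)(CCO)OO1
F3 | step 9 | tert-butyl{2-[(3S)-5-methoxy-3,5-dimethyl-1,2-dioxolan-3-yl]ethoxy}diphenylsilane (both configurations at C5) | COC1(C)C[C@](C)(CCO[Si](c2ccccc2)(c2ccccc2)C(C)(C)C)OO1
F4 | step 8 | (3R)-3-[(2-methoxypropan-2-yl)peroxy]-3,5-dimethylhex-5-en-1-ol | C=C(C)C[C@](C)(CCO)OOC(C)(C)OC
F5 | step 8 | tert-butyl({(3R)-3-[(2-methoxypropan-2-yl)peroxy]-3,5-dimethylhex-5-en-1-yl}oxy)diphenylsilane | C=C(C)C[C@](C)(CCO[Si](c1ccccc1)(c1ccccc1)C(C)(C)C)OOC(C)(C)OC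
F6 | step 10 | 2-[(3S,5S)-5-{2-[(tert-butyldiphenylsilyl)oxy]ethyl}-3,5-dimethyl-1,2-dioxolan-3-yl]ethan-1-ol | C[C@]1(CCO)C[C@](C)(CCO[Si](c2ccccc2)(c2ccccc2)C(C)(C)C)OO1
F7 | step 12 | 2-[(3S,5S)-5-{2-[(tert-butyldiphenylsilyl)oxy]ethyl}-3,5-dimethyl-1,2-dioxolan-3-yl]ethyl trifluoromethanesulfonate | C[C@]1(CCOS(=O)(=O)C(F)(F)F)C[C@](C)(CCO[Si](c2ccccc2)(c2ccccc2)C(C)(C)C)OO1
F8 | step 12 | (oct-7-yn-1-yl)benzene | C#CCCCCCCc1ccccc1
F9 | step 12 | tert-butyl{2-[(3S,5S)-3,5-dimethyl-5-(10-phenyldec-3-yn-1-yl)-1,2-dioxolan-3-yl]ethoxy}diphenylsilane | C[C@]1(CCC#CCCCCCCc2ccccc2)C[C@](C)(CCO[Si](c2ccccc2)(c2ccccc2)C(C)(C)C)OO1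
A1 | alternative 1 | 3,5-dimethoxy-3,5-dimethyl-1,2-dioxolane (mixture of stereoisomers) | COC1(C)CC(C)(OC)OO1
A2 | alternative 1 | allyltrimethylsilane | C=CC[Si](C)(C)C
A3 | alternative 1 | (3S,5S)-3,5-dimethyl-3,5-di(prop-2-en-1-yl)-1,2-dioxolane | C[C@]1(CC=C)C[C@](C)(CC=C)OO1
A4 | alternative 2 | (2R,2′R)-2,2′-methylenebis(2-methyloxetane) | C[C@@]1(CCO1)C[C@@]2(C)CCO2
A5 | alternative 2 | 2,2′-[(3S,5S)-3,5-dimethyl-1,2-dioxolane-3,5-diyl]di(ethan-1-ol) | C[C@]1(CCO)C[C@](C)(CCO)OO1
A6 | alternative 3 | triethyl[(2-methoxy-12-phenyldodecan-2-yl)peroxy]silane (racemic) | CC[Si](CC)(CC)OOC(C)(OC)CCCCCCCCCCc1ccccc1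
A7 | alternative 3 | tert-butyl[(3-methylbut-3-en-1-yl)oxy]diphenylsilane | C=C(C)CCO[Si](c1ccccc1)(c1ccccc1)C(C)(C)C
A8 | alternative 3 | tert-butyl{2-[(3S,5S)-3,5-dimethyl-5-(10-phenyldecyl)-1,2-dioxolan-3-yl]ethoxy}diphenylsilane | C[C@]1(CCCCCCCCCCc2ccccc2)C[C@](C)(CCO[Si](c2ccccc2)(c2ccccc2)C(C)(C)C)OO1
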